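**Retrosynthetic overview**
1. The target is a 1,2-dioxane (O–O, C3, C4, C5, C6) cis-fused along C3–C4 to a γ-lactone (C1, C2, C3, C4, O). The plan rests on C4 and C6 both being methyl-bearing, oxygen-bearing quaternary carbons set 1,3 across the C5 methylene: one O–O bridge over them is a meso 3,5-dimethyl-1,2-dioxolane, and moving the C4-bound peroxide oxygen to neighbouring C3 gives the dioxane and leaves C4 free for the lactone oxygen.
2. Last disconnections: C7=C8 (Wittig with a phenyl-terminated C11 ylide, then diimide) and the lactone C1–O bond (C1 acid from an allyl group on C3 by ozonolysis and chlorite oxidation).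
3. Key disconnection: the dioxane C3–O bond and the C4–OAc bond, traced back to a dioxolan-3-yl carbinyl chloromethanesulfonate through an oxirane-fused peroxonium ion (1,2-peroxide shift, inversion at C3 and at C4).
4. The sulfonate comes from the meso dioxolane diol (2,4-dimethylpenta-1,4-diene, bis-epoxidation, double perhydrolysis) by lipase monoacetylation, oxidation, Brown allylation and sulfonylation.
5. Ring order: 1,2-dioxolane (step 2), 1,2-dioxane by ring enlargement (step 7), γ-lactone (step 10).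

Key step: step 7

Remark on the chemistry: atoms carry the plakortolide numbering (C1 lactone carbonyl, C2, C3 CH–OO, C4 C(CH3)–O, C5, C6 C(CH3)–OO, C7 first chain carbon), and the monocyclic dioxanes are numbered O1, O2, C3 (the CH carbon) to C6 to match. It is assumed that screening provides a lipase that acylates the hydroxymethyl group on the (R)-configured ring carbon of meso diol 4; should the best enzyme prefer the other arm, hydrolysis of the meso diacetate with that enzyme would lead to the same monoacetate 5.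

**Step 1**
Reactants: 1 2,4-dimethylpenta-1,4-diene
Product: 2 2,2'-methylenebis(2-methyloxirane), meso isomer formed together with the racemic diastereomer and used as the mixture
Conditions: mCPBA (2.3 equiv), NaHCO3, CH2Cl2, 0 °C → rt
Reagents that add atoms: mCPBA (3-chloroperoxybenzoic acid), OOC(=O)c1cccc(Cl)c1
Why: Prilezhaev epoxidation of both 1,1-disubstituted alkenes; the two oxidations are independent, so no diastereocontrol is expected and the meso bis-epoxide forms together with the racemic one (the unwanted series is removed after step 2).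

**Step 2**
Reactants: 2 2,2'-methylenebis(2-methyloxirane)
Product: 4 [(3R,5S)-3,5-dimethyl-1,2-dioxolane-3,5-diyl]dimethanol (cis-meso), via hydroperoxy epoxide 3 (not isolated)
Conditions: H2O2 (anhydrous, in Et2O, excess), H3PMo12O40 (cat.), Et2O, 0 °C → rt; chromatography to remove the trans (racemic) diol
Reagents that add atoms: hydrogen peroxide, OO
Why: Acid-catalysed perhydrolysis opens one 2,2-disubstituted epoxide at its tertiary carbon to the β-hydroxy hydroperoxide 3, whose OOH group (an α-effect nucleophile, expected to outrun the new primary OH) then opens the second protonated epoxide at its tertiary carbon in a 5-exo-tet closure; since both openings should go mainly with inversion, the meso bis-epoxide is expected to give the cis (meso) dioxolane and the racemic one the trans diol.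

**Step 3**
Reactants: 4 [(3R,5S)-3,5-dimethyl-1,2-dioxolane-3,5-diyl]dimethanol
Product: 5 [(3R,5S)-5-(hydroxymethyl)-3,5-dimethyl-1,2-dioxolan-3-yl]methyl acetate
Conditions: lipase PS (Burkholderia cepacia, immobilised), vinyl acetate, tBuOMe, rt
Reagents that add atoms: vinyl acetate, CC(=O)OC=C
Why: Lipase-catalysed irreversible transesterification (enzymatic desymmetrisation of a meso diol) acylates one of the two enantiotopic hydroxymethyl groups, here the one on the R-configured ring carbon, and thereby fixes the absolute configuration of both quaternary carbons (later C4 and C6) in one operation.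

**Step 4**
Reactants: 5 [(3R,5S)-5-(hydroxymethyl)-3,5-dimethyl-1,2-dioxolan-3-yl]methyl acetate
Product: 6 [(3R,5S)-5-formyl-3,5-dimethyl-1,2-dioxolan-3-yl]methyl acetate
Conditions: Dess–Martin periodinane, NaHCO3, CH2Cl2, 0 °C → rt
Reagents that add atoms: none
Why: Dess–Martin oxidation of the primary alcohol under buffered conditions that do not touch the dialkyl peroxide; the aldehyde sits on a fully substituted carbon, so neither epimerisation nor Kornblum–DeLaMare cleavage is possible.

**Step 5**
Reactants: 6 [(3R,5S)-5-formyl-3,5-dimethyl-1,2-dioxolan-3-yl]methyl acetate; 7 allylmagnesium bromide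
Product: 9 [(3R,5S)-5-[(1S)-1-hydroxybut-3-enyl]-3,5-dimethyl-1,2-dioxolan-3-yl]methyl acetate, via (−)-B-allyldiisopinocampheylborane 8 (not isolated)
Conditions: (−)-Ipc2BOMe, 7, Et2O, 0 °C → rt, Mg salts filtered off; 6, Et2O, −78 °C; then pH 7 phosphate buffer, 30% H2O2, MeOH, 0 °C
Reagents that add atoms: none
Why: Brown asymmetric allylboration through a closed six-membered (Zimmerman–Traxler) transition state: the reagent made from (−)-Ipc2BOMe (of (+)-α-pinene origin) is expected to add allyl to the si face of the aldehyde under reagent control and so to set the (S)-carbinol that becomes C3, and the buffered peroxide work-up spares the acetate and the O–O bond.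

**Step 6**
Reactants: 9 [(3R,5S)-5-[(1S)-1-hydroxybut-3-enyl]-3,5-dimethyl-1,2-dioxolan-3-yl]methyl acetate
Product: 10 (1S)-1-[(3S,5R)-5-(acetoxymethyl)-3,5-dimethyl-1,2-dioxolan-3-yl]but-3-enyl chloromethanesulfonate
Conditions: ClCH2SO2Cl, pyridine, CH2Cl2, 0 °C
Reagents that add atoms: chloromethanesulfonyl chloride, ClCS(Cl)(=O)=O
Why: O-Sulfonylation of the hindered secondary alcohol (retention at C3) installs a leaving group that ionises more easily than a mesylate but is still isolable.

**Step 7**
Reactants: 10 (1S)-1-[(3S,5R)-5-(acetoxymethyl)-3,5-dimethyl-1,2-dioxolan-3-yl]but-3-enyl chloromethanesulfonate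
Product: 12 [(3R,4R,6R)-4-acetoxy-3-allyl-4,6-dimethyl-1,2-dioxan-6-yl]methyl acetate, via bicyclic peroxonium ion 11 (not isolated)
Conditions: Zn(OAc)2 (excess), AcOH, 50–60 °C
Reagents that add atoms: zinc acetate (acetate is transferred), CC(=O)[O-].CC(=O)[O-].[Zn+2]
Why: Proposed new method: on warming with zinc acetate the peroxide oxygen on C4, which reaches an anti-periplanar position to the C3–O sulfonate bond by rotation about C3–C4, displaces chloromethanesulfonate to give the oxirane-fused 1,2-dioxolan-1-ium ion 11, and acetate then opens the three-membered ring at tertiary C4 from the side opposite the departing oxygen, so that the oxygen has moved from C4 to C3 and the dioxolane has become the 1,2-dioxane (O–O–C3–C4–C5–C6). The closest known reactions are the zinc acetate-promoted enlargement of tetrahydrofuran-2-ylmethyl sulfonates to tetrahydropyrans through bicyclic oxonium ions and the silver-assisted formation of dialkylperoxonium ions from β-halo peroxides; a peroxide oxygen as the migrating neighbour in a ring enlargement is the untested part. The six-membered ring is closed by C3–O bond formation in a 3-exo-tet attack on the sulfonate carbon followed by cleavage of the C4–O fusion bond of the onium ion, that is by ring enlargement and not by a direct 6-endo closure. C3 is set by inversion of the Brown-derived (S)-carbinol and C4 by inversion of the lipase-derived quaternary centre, which places the C4 acetate cis to the C3 allyl group as the cis-fused lactone requires, while C6 is untouched. The step needs neighbouring-group participation to beat direct acetolysis or elimination at C3, and opening at C4 rather than at C3: the hindered neopentyl-type C3 and the weakly basic ionising medium favour participation, and the tertiary, more cation-stabilising C4 together with relief of dioxolane strain favours cleavage of the C4–O bond.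

**Step 8**
Reactants: 12 [(3R,4R,6R)-4-acetoxy-3-allyl-4,6-dimethyl-1,2-dioxan-6-yl]methyl acetate
Product: 13 2-[(3R,4R,6R)-4-acetoxy-6-(acetoxymethyl)-4,6-dimethyl-1,2-dioxan-3-yl]acetaldehyde
Conditions: O3, CH2Cl2/MeOH, NaHCO3, −78 °C; then Me2S, −78 °C → rt
Reagents that add atoms: ozone, [O-][O+]=O
Why: Ozonolysis of the terminal alkene with dimethyl sulfide work-up, which reduces the methoxy hydroperoxide but not the hindered dialkyl peroxide; no stereocentre is involved and the β-peroxy aldehyde is carried on crude.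

**Step 9**
Reactants: 13 2-[(3R,4R,6R)-4-acetoxy-6-(acetoxymethyl)-4,6-dimethyl-1,2-dioxan-3-yl]acetaldehyde
Product: 14 2-[(3R,4R,6R)-4-acetoxy-6-(acetoxymethyl)-4,6-dimethyl-1,2-dioxan-3-yl]acetic acid
Conditions: NaClO2, NaH2PO4, 2-methylbut-2-ene, tBuOH/H2O, 0 °C → rt
Reagents that add atoms: sodium chlorite, [Na+].[O-]Cl=O
Why: Pinnick (chlorite) oxidation converts the aldehyde into the acid under mildly acidic conditions that avoid enolisation and β-elimination of the peroxide.

**Step 10**
Reactants: 14 2-[(3R,4R,6R)-4-acetoxy-6-(acetoxymethyl)-4,6-dimethyl-1,2-dioxan-3-yl]acetic acid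
Product: 16 (3R,4aR,7aR)-3-(hydroxymethyl)-3,4a-dimethyl-4,4a,7,7a-tetrahydrofuro[3,2-c][1,2]dioxin-6(3H)-one, via dihydroxy acid 15 (not isolated)
Conditions: LiOH, THF/H2O, 0 °C → rt; 1 M HCl to pH 3; PPTS (cat.), CH2Cl2, rt
Reagents that add atoms: none
Why: Saponification of both acetates is done at the carboxylate stage, where no acidic α-hydrogen can set off β-elimination of the peroxide, and acidification then lets the C4 hydroxyl and the C3 acetic acid chain, held cis by step 7, close the γ-lactone by acyl substitution (5-exo-trig, retention at C4).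

**Step 11**
Reactants: 16 (3R,4aR,7aR)-3-(hydroxymethyl)-3,4a-dimethyl-4,4a,7,7a-tetrahydrofuro[3,2-c][1,2]dioxin-6(3H)-one
Product: 17 (3R,4aR,7aR)-3,4a-dimethyl-6-oxohexahydrofuro[3,2-c][1,2]dioxine-3-carbaldehyde
Conditions: Dess–Martin periodinane, NaHCO3, CH2Cl2, 0 °C → rt
Reagents that add atoms: none
Why: Dess–Martin oxidation of the primary C7 alcohol gives an aldehyde on a fully substituted carbon, so C6 cannot epimerise, and the neutral buffered medium leaves lactone and peroxide alone.

**Step 12**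
Reactants: 18 11-bromoundecan-1-ol; 19 phenylmagnesium bromide
Product: 20 11-phenylundecan-1-ol
Conditions: 19 (2.5 equiv), Li2CuCl4 (cat.), THF, −10 °C → rt; aq. NH4Cl
Reagents that add atoms: none
Why: Copper-catalysed (Kochi-type) cross-coupling of the aryl Grignard reagent with the primary alkyl bromide; the first equivalent of 19 only converts the hydroxyl into its inert magnesium alkoxide.

**Step 13**
Reactants: 20 11-phenylundecan-1-ol
Product: 21 (11-bromoundecyl)benzene
Conditions: CBr4, PPh3, CH2Cl2, 0 °C → rt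
Reagents that add atoms: carbon tetrabromide, BrC(Br)(Br)Br
Why: Appel reaction converts the primary alcohol into the bromide by SN2 displacement of the oxyphosphonium intermediate.

**Step 14**
Reactants: 21 (11-bromoundecyl)benzene
Product: 22 (11-phenylundecyl)triphenylphosphonium bromide
Conditions: PPh3, MeCN, reflux
Reagents that add atoms: triphenylphosphine, c1ccc(cc1)P(c1ccccc1)c1ccccc1
Why: SN2 quaternisation of triphenylphosphine by the primary bromide gives the Wittig salt.

**Step 15**
Reactants: 17 (3R,4aR,7aR)-3,4a-dimethyl-6-oxohexahydrofuro[3,2-c][1,2]dioxine-3-carbaldehyde; 22 (11-phenylundecyl)triphenylphosphonium bromide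
Product: 24 (3R,4aR,7aR)-3,4a-dimethyl-3-[(1Z)-12-phenyldodec-1-enyl]-4,4a,7,7a-tetrahydrofuro[3,2-c][1,2]dioxin-6(3H)-one, via phosphonium ylide 23 (not isolated)
Conditions: 22, NaN(SiMe3)2, THF, 0 °C; ylide solution (1.05 equiv) added to 17, THF, −78 °C → −20 °C; aq. NH4Cl
Reagents that add atoms: none
Why: Wittig olefination with a non-stabilised ylide, which adds to the aldehyde at −78 °C much faster than it deprotonates or attacks the lactone; the Z alkene is expected, but the geometry is of no consequence because the double bond is reduced next.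

**Step 16**
Reactants: 24 (3R,4aR,7aR)-3,4a-dimethyl-3-[(1Z)-12-phenyldodec-1-enyl]-4,4a,7,7a-tetrahydrofuro[3,2-c][1,2]dioxin-6(3H)-one
Product: 25 plakortolide K, (3S,4aR,7aR)-3,4a-dimethyl-3-(12-phenyldodecyl)-4,4a,7,7a-tetrahydrofuro[3,2-c][1,2]dioxin-6(3H)-one
Conditions: KO2CN=NCO2K (excess, in portions), AcOH, MeOH/CH2Cl2, 0 °C → rt
Reagents that add atoms: none
Why: Diimide, set free from potassium azodicarboxylate, transfers two hydrogens to the C=C bond in a concerted syn addition and touches neither the O–O bond nor the lactone, so no stereocentre changes (the descriptor at C6 goes from R to S only through the priority rules).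

**Compound list**
1 | 2,4-dimethylpenta-1,4-diene | CC(=C)CC(C)=C | starting material
2 | 2,2'-methylenebis(2-methyloxirane), meso isomer shown, formed with the racemic diastereomer | C[C@]1(CO1)C[C@@]1(C)CO1 | intermediate
3 | (2S)-2-hydroperoxy-2-methyl-3-[(2S)-2-methyloxiran-2-yl]propan-1-ol (racemic, from meso-2) | C[C@@](OO)(CO)C[C@@]1(C)CO1 | intermediate (not isolated)
4 | [(3R,5S)-3,5-dimethyl-1,2-dioxolane-3,5-diyl]dimethanol (cis, meso) | OC[C@@]1(C)C[C@@](C)(CO)OO1 | intermediate
5 | [(3R,5S)-5-(hydroxymethyl)-3,5-dimethyl-1,2-dioxolan-3-yl]methyl acetate | CC(=O)OC[C@@]1(C)C[C@@](C)(CO)OO1 | intermediate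
6 | [(3R,5S)-5-formyl-3,5-dimethyl-1,2-dioxolan-3-yl]methyl acetate | CC(=O)OC[C@@]1(C)C[C@@](C)(C=O)OO1 | intermediate
7 | allylmagnesium bromide | C=CC[Mg]Br | starting material
8 | (−)-B-allyldiisopinocampheylborane | C=CCB([C@@H]1C[C@@H]2C[C@H]([C@H]1C)C2(C)C)[C@@H]1C[C@@H]2C[C@H]([C@H]1C)C2(C)C | intermediate (not isolated)
9 | [(3R,5S)-5-[(1S)-1-hydroxybut-3-enyl]-3,5-dimethyl-1,2-dioxolan-3-yl]methyl acetate | CC(=O)OC[C@@]1(C)C[C@@](C)([C@H](CC=C)O)OO1 | intermediate
10 | (1S)-1-[(3S,5R)-5-(acetoxymethyl)-3,5-dimethyl-1,2-dioxolan-3-yl]but-3-enyl chloromethanesulfonate | CC(=O)OC[C@@]1(C)C[C@@](C)([C@H](CC=C)OS(=O)(=O)CCl)OO1 | intermediate (key-step precursor)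
11 | 3-(acetoxymethyl)-6-allyl-3,5-dimethyl-1,2-dioxabicyclo[3.1.0]hexan-1-ium (oxirane-fused dioxolanium ion, C3 inverted) | CC(=O)OC[C@@]1(C)C[C@@]2(C)[C@@H](CC=C)[O+]2O1 | intermediate (not isolated)
12 | [(3R,4R,6R)-4-acetoxy-3-allyl-4,6-dimethyl-1,2-dioxan-6-yl]methyl acetate | CC(=O)OC[C@@]1(C)C[C@@](C)(OC(C)=O)[C@@H](CC=C)OO1 | intermediate (key-step product)
13 | 2-[(3R,4R,6R)-4-acetoxy-6-(acetoxymethyl)-4,6-dimethyl-1,2-dioxan-3-yl]acetaldehyde | CC(=O)OC[C@@]1(C)C[C@@](C)(OC(C)=O)[C@@H](CC=O)OO1 | intermediate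
14 | 2-[(3R,4R,6R)-4-acetoxy-6-(acetoxymethyl)-4,6-dimethyl-1,2-dioxan-3-yl]acetic acid | CC(=O)OC[C@@]1(C)C[C@@](C)(OC(C)=O)[C@@H](CC(=O)O)OO1 | intermediate
15 | 2-[(3R,4R,6R)-4-hydroxy-6-(hydroxymethyl)-4,6-dimethyl-1,2-dioxan-3-yl]acetic acid | OC[C@@]1(C)C[C@@](C)(O)[C@@H](CC(=O)O)OO1 | intermediate (not isolated)
16 | (3R,4aR,7aR)-3-(hydroxymethyl)-3,4a-dimethyl-4,4a,7,7a-tetrahydrofuro[3,2-c][1,2]dioxin-6(3H)-one | C[C@]1(CO)C[C@@]2(C)OC(=O)C[C@H]2OO1 | intermediate
17 | (3R,4aR,7aR)-3,4a-dimethyl-6-oxohexahydrofuro[3,2-c][1,2]dioxine-3-carbaldehyde | C[C@]1(C=O)C[C@@]2(C)OC(=O)C[C@H]2OO1 | intermediate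
18 | 11-bromoundecan-1-ol | OCCCCCCCCCCCBr | starting material
19 | phenylmagnesium bromide | Br[Mg]c1ccccc1 | starting material
20 | 11-phenylundecan-1-ol | OCCCCCCCCCCCc1ccccc1 | intermediate
21 | (11-bromoundecyl)benzene | BrCCCCCCCCCCCc1ccccc1 | intermediate
22 | (11-phenylundecyl)triphenylphosphonium bromide | [Br-].c1ccccc1CCCCCCCCCCC[P+](c1ccccc1)(c1ccccc1)c1ccccc1 | intermediate
23 | (11-phenylundecylidene)triphenylphosphorane | c1ccccc1CCCCCCCCCCC=P(c1ccccc1)(c1ccccc1)c1ccccc1 | intermediate (not isolated)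
24 | (3R,4aR,7aR)-3,4a-dimethyl-3-[(1Z)-12-phenyldodec-1-enyl]-4,4a,7,7a-tetrahydrofuro[3,2-c][1,2]dioxin-6(3H)-one | C[C@]1(/C=C\CCCCCCCCCCc2ccccc2)C[C@@]2(C)OC(=O)C[C@H]2OO1 | intermediate
25 | plakortolide K, (3S,4aR,7aR)-3,4a-dimethyl-3-(12-phenyldodecyl)-4,4a,7,7a-tetrahydrofuro[3,2-c][1,2]dioxin-6(3H)-one | C[C@]1(CCCCCCCCCCCCc2ccccc2)C[C@@]2(C)OC(=O)C[C@H]2OO1 | target

**Step count and risks**
Total: 16 steps. Longest linear sequence: 13 steps (steps 1–11, 15, 16); the phosphonium salt 22 takes 3 steps (12–14).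

Steps most likely to fail:

1. Step 7 (proposed new method). The peroxide oxygen may be too weak a neighbouring group, so that elimination towards the allyl group or direct acetolysis at C3 takes over. The onium ion may also be opened at C3 (return to a dioxolane), or C4 may ionise fully with loss of configuration or heterolysis of the O–O bond.
Fallback with known chemistry, from 5 back to 16. The two arms of 5 change roles: the acetoxymethyl carbon becomes C4 with retention and the hydroxymethyl carbon becomes C6 with inversion, which leads to the same enantiomer.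
 - Zn/AcOH cleaves the O–O bond of 5 to (2R,4S)-2,4,5-trihydroxy-2,4-dimethylpentyl acetate F1.
 - 2,2-Dimethoxypropane/PPTS masks the terminal 1,2-diol as (2R)-2-hydroxy-2-methyl-3-[(4S)-2,2,4-trimethyl-1,3-dioxolan-4-yl]propyl acetate F2.
 - K2CO3/MeOH gives (2R)-2-methyl-3-[(4S)-2,2,4-trimethyl-1,3-dioxolan-4-yl]propane-1,2-diol F3.
 - TEMPO/PhI(OAc)2 gives (2R)-2-hydroxy-2-methyl-3-[(4S)-2,2,4-trimethyl-1,3-dioxolan-4-yl]propanal F4.
 - Ph3P=C=C=O (toluene, 80 °C) acylates the tertiary hydroxyl to the (triphenylphosphoranylidene)acetate of F4, F5 (not isolated), which closes by intramolecular Wittig reaction to (5R)-5-methyl-5-{[(4S)-2,2,4-trimethyl-1,3-dioxolan-4-yl]methyl}furan-2(5H)-one F6.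
 - Aqueous AcOH frees (5R)-5-[(2S)-2,3-dihydroxy-2-methylpropyl]-5-methylfuran-2(5H)-one F7.
 - TsCl/pyridine gives (2S)-2-hydroxy-2-methyl-3-[(2R)-2-methyl-5-oxo-2,5-dihydrofuran-2-yl]propyl 4-methylbenzenesulfonate F8.
 - DBU closes (5R)-5-methyl-5-{[(2S)-2-methyloxiran-2-yl]methyl}furan-2(5H)-one F9 with retention at the tertiary carbon.
 - H3PMo12O40-catalysed perhydrolysis with ethereal H2O2 opens the epoxide at the tertiary carbon with inversion to (5R)-5-[(2R)-2-hydroperoxy-3-hydroxy-2-methylpropyl]-5-methylfuran-2(5H)-one F10.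
 - Et2NH in CF3CH2OH brings about the intramolecular oxa-Michael addition of the hydroperoxide to the butenolide, which can only close cis and gives 16.

2. Step 2. The primary hydroxyl freed by the first perhydrolysis may compete with the hydroperoxide for the second epoxide (tetrahydrofuran formation). Both epoxides may be opened by external H2O2, or stereospecificity at the tertiary carbons may be partly lost.
Fallback from 2 back to 4, in which no free hydroxyl is present at the ring closure:
 - Diethylaluminium 2,2,6,6-tetramethylpiperidide (1 equiv, toluene, 0 °C) isomerises one epoxide to the allylic alcohol 2-[(2-methyloxiran-2-yl)methyl]prop-2-en-1-ol F11.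
 - Ac2O/pyridine gives 2-[(2-methyloxiran-2-yl)methyl]prop-2-enyl acetate F12.
 - Mukaiyama–Isayama hydroperoxysilylation (Co(acac)2 cat., O2, Et3SiH, ClCH2CH2Cl) gives 2-methyl-3-(2-methyloxiran-2-yl)-2-(triethylsilylperoxy)propyl acetate F13.
 - TsOH·H2O in wet CH2Cl2 removes the silyl group to 2-hydroperoxy-2-methyl-3-(2-methyloxiran-2-yl)propyl acetate F14 (not isolated), which opens the epoxide 5-exo at the tertiary carbon to racemic cis-[5-(hydroxymethyl)-3,5-dimethyl-1,2-dioxolan-3-yl]methyl acetate F15 (with its trans isomer).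
 - K2CO3/MeOH and chromatographic removal of the trans diol give 4.

3. Step 15. The basic ylide may deprotonate C2 of the lactone and set off β-elimination of the peroxide (retro-oxa-Michael opening), or it may add to the lactone carbonyl; either way ylide is consumed.
Fallback from 14 back to 25, with the olefination done on a carboxylate that cannot eliminate:
 - K2CO3/MeOH at 0 °C removes only the primary acetate to give 2-[(3R,4R,6R)-4-acetoxy-6-(hydroxymethyl)-4,6-dimethyl-1,2-dioxan-3-yl]acetic acid F16.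
 - Dess–Martin oxidation gives 2-[(3R,4R,6R)-4-acetoxy-6-formyl-4,6-dimethyl-1,2-dioxan-3-yl]acetic acid F17.
 - Ylide 23 (2.2 equiv, the first equivalent forming the carboxylate) gives 2-{(3R,4R,6R)-4-acetoxy-4,6-dimethyl-6-[(1Z)-12-phenyldodec-1-enyl]-1,2-dioxan-3-yl}acetic acid F18.
 - Diimide gives 2-[(3R,4R,6S)-4-acetoxy-4,6-dimethyl-6-(12-phenyldodecyl)-1,2-dioxan-3-yl]acetic acid F19.
 - LiOH then acid removes the tertiary acetate to 2-[(3R,4R,6S)-4-hydroxy-4,6-dimethyl-6-(12-phenyldodecyl)-1,2-dioxan-3-yl]acetic acid F20, which lactonises to 25.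

**Further compounds**
F1 | step 7 | (2R,4S)-2,4,5-trihydroxy-2,4-dimethylpentyl acetate | CC(=O)OC[C@@](O)(C)C[C@@](C)(CO)O
F2 | step 7 | (2R)-2-hydroxy-2-methyl-3-[(4S)-2,2,4-trimethyl-1,3-dioxolan-4-yl]propyl acetate | CC(=O)OC[C@@](O)(C)C[C@@]1(C)COC(C)(C)O1
F3 | step 7 | (2R)-2-methyl-3-[(4S)-2,2,4-trimethyl-1,3-dioxolan-4-yl]propane-1,2-diol | OC[C@@](O)(C)C[C@@]1(C)COC(C)(C)O1
F4 | step 7 | (2R)-2-hydroxy-2-methyl-3-[(4S)-2,2,4-trimethyl-1,3-dioxolan-4-yl]propanal | O=C[C@@](O)(C)C[C@@]1(C)COC(C)(C)O1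
F5 | step 7 | (2R)-2-methyl-1-oxo-3-[(4S)-2,2,4-trimethyl-1,3-dioxolan-4-yl]propan-2-yl (triphenylphosphoranylidene)acetate | O=C[C@@](OC(=O)C=P(c1ccccc1)(c1ccccc1)c1ccccc1)(C)C[C@@]1(C)COC(C)(C)O1
F6 | step 7 | (5R)-5-methyl-5-{[(4S)-2,2,4-trimethyl-1,3-dioxolan-4-yl]methyl}furan-2(5H)-one | O=C1C=C[C@@](C)(C[C@@]2(C)COC(C)(C)O2)O1
F7 | step 7 | (5R)-5-[(2S)-2,3-dihydroxy-2-methylpropyl]-5-methylfuran-2(5H)-one | O=C1C=C[C@@](C)(C[C@](C)(O)CO)O1
F8 | step 7 | (2S)-2-hydroxy-2-methyl-3-[(2R)-2-methyl-5-oxo-2,5-dihydrofuran-2-yl]propyl 4-methylbenzenesulfonate | O=C1C=C[C@@](C)(C[C@](C)(O)COS(=O)(=O)c2ccc(C)cc2)O1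
F9 | step 7 | (5R)-5-methyl-5-{[(2S)-2-methyloxiran-2-yl]methyl}furan-2(5H)-one | O=C1C=C[C@@](C)(C[C@@]2(C)CO2)O1
F10 | step 7 | (5R)-5-[(2R)-2-hydroperoxy-3-hydroxy-2-methylpropyl]-5-methylfuran-2(5H)-one | O=C1C=C[C@@](C)(C[C@](C)(CO)OO)O1
F11 | step 2 | 2-[(2-methyloxiran-2-yl)methyl]prop-2-en-1-ol (racemic) | OCC(=C)CC1(C)CO1
F12 | step 2 | 2-[(2-methyloxiran-2-yl)methyl]prop-2-enyl acetate (racemic) | CC(=O)OCC(=C)CC1(C)CO1
F13 | step 2 | 2-methyl-3-(2-methyloxiran-2-yl)-2-(triethylsilylperoxy)propyl acetate (diastereomer mixture) | CC(=O)OCC(C)(OO[Si](CC)(CC)CC)CC1(C)CO1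
F14 | step 2 | 2-hydroperoxy-2-methyl-3-(2-methyloxiran-2-yl)propyl acetate (diastereomer mixture) | CC(=O)OCC(C)(OO)CC1(C)CO1
F15 | step 2 | cis-[5-(hydroxymethyl)-3,5-dimethyl-1,2-dioxolan-3-yl]methyl acetate (racemate of 5, relative configuration shown) | CC(=O)OC[C@@]1(C)C[C@@](C)(CO)OO1
F16 | step 15 | 2-[(3R,4R,6R)-4-acetoxy-6-(hydroxymethyl)-4,6-dimethyl-1,2-dioxan-3-yl]acetic acid | OC[C@@]1(C)C[C@@](C)(OC(C)=O)[C@@H](CC(=O)O)OO1
F17 | step 15 | 2-[(3R,4R,6R)-4-acetoxy-6-formyl-4,6-dimethyl-1,2-dioxan-3-yl]acetic acid | O=C[C@@]1(C)C[C@@](C)(OC(C)=O)[C@@H](CC(=O)O)OO1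
F18 | step 15 | 2-{(3R,4R,6R)-4-acetoxy-4,6-dimethyl-6-[(1Z)-12-phenyldodec-1-enyl]-1,2-dioxan-3-yl}acetic acid | c1ccccc1CCCCCCCCCC/C=C\[C@@]1(C)C[C@@](C)(OC(C)=O)[C@@H](CC(=O)O)OO1
F19 | step 15 | 2-[(3R,4R,6S)-4-acetoxy-4,6-dimethyl-6-(12-phenyldodecyl)-1,2-dioxan-3-yl]acetic acid | c1ccccc1CCCCCCCCCCCC[C@@]1(C)C[C@@](C)(OC(C)=O)[C@@H](CC(=O)O)OO1
F20 | step 15 | 2-[(3R,4R,6S)-4-hydroxy-4,6-dimethyl-6-(12-phenyldodecyl)-1,2-dioxan-3-yl]acetic acid | c1ccccc1CCCCCCCCCCCC[C@@]1(C)C[C@@](C)(O)[C@@H](CC(=O)O)OO1
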